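(All runs are calculated on assumed constants, noise included.)

If the impurity takes the racemization catalyst out one for one, a flask can be judged by a subtraction before it is started. That was how I decided whether to leave the charge of the next flask as it stood.

the same everywhere: left-handed substrate 0.73 M; right-handed substrate 0.73 M; solid reagent 1.82 M; free catalyst 15 mM; racemization catalyst 1.5 mM
- Thursday's: impurity 0.80 mM; run made earlier
- Wednesday's: impurity 1.2 mM; run made earlier
- flask: impurity 1.6 mM; time 1.5 h

| run | time / min | left-handed product / % | right-handed product / % |
|---|---|---|---|
| Thursday's | 6.00 | 27.0 | 0.1 |
| Thursday's | 20.0 | 66.3 | 0.4 |
| Thursday's | 40.0 | 89.6 | 0.9 |
| Thursday's | 50.0 | 94.2 | 0.7 |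
| Wednesday's | 4.00 | 17.5 | 0.2 |
| Wednesday's | 10.0 | 40.3 | 0.3 |
| Wednesday's | 25.0 | 73.8 | 0.3 |
| Wednesday's | 50.0 | 93.3 | 1.0 |

(standard deviation of a reading: 0.3 percentage points)

- free catalyst is single-handed; left-handed substrate and right-handed substrate are mirror images of each other, charged as a racemate, each of them at the stated concentration
- solid, in amounts per volume of the solution: solid reagent
- what may be going on: racemization catalyst + impurity -> spent catalyst B; left-handed substrate + racemization catalyst <-> right-handed substrate + racemization catalyst; coupling partner + racemization catalyst -> spent catalyst A; coupling partner + free catalyst + right-handed substrate -> free catalyst + right-handed product; solid reagent <-> coupling partner; coupling partner + free catalyst + left-handed substrate -> free catalyst + left-handed product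
- at the start none of the solid reagent is in solution
- an excess is below zero if the other one leads

- left-handed product and right-handed product together, in percent of the left-handed substrate and right-handed substrate charged together, at 1.5 h
- excess of left-handed product over right-handed product in the product at 1.5 h
- whether the exchange between left-handed substrate and right-handed substrate keeps pace with the reaction: how far the product's excess at 1.5 h gets from its value without exchange to its value with instant exchange (above 80 % keeps pace, below 20 % hardly takes part, else lags behind)

I called the surviving share the part of the charged racemization catalyst left after subtracting the impurity charged, and it was 46.7 % for Thursday's run and 20.0 % for Wednesday's. Left-handed substrate was half of the charge, yet even Wednesday's run, with a smaller share than Thursday's, stood at 93.3 % left-handed product after 50.0 min. The right-handed substrate must have crossed over in that run, so a share of 20.0 % had been enough there.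

For the new flask the share was −6.67 %: with 1.6 mM of impurity, more than the 1.5 mM of racemization catalyst, the subtraction came out below zero. So I left the charge alone and booked the flask as a resolution, with left-handed product stopping near half of the charge and right-handed product as a small correction on top.

The forecast said the same: 54 % in all, an excess of 86 %, and exchange that hardly takes part, since “this becomes a plain kinetic resolution”.

The flask gave 54.9 % with an excess of 85.3 %, and the exchange hardly takes part. It got 7.9 % of the way, and left-handed product ended at 50.9 %. The share of −6.67 % also says how much impurity stays over, 6.25 % of its own charge; the flask held 6.5 % of it, with racemization catalyst at 0 %.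

    racemization catalyst + impurity → spent catalyst B (k = 234 /M/s)
    left-handed substrate + racemization catalyst ⇌ right-handed substrate + racemization catalyst, rate k2*[racemization catalyst]*[left-handed substrate] forward; the back reaction follows from the equilibrium constant (k = 67.5 /M/s)
    coupling partner + racemization catalyst → spent catalyst A (k = 0.0135 /M/s)
    coupling partner + free catalyst + right-handed substrate → free catalyst + right-handed product (k = 0.0254 /M²/s)
    solid reagent ⇌ coupling partner, rate k5*(cs5 - [coupling partner]) while solid is left; crystals form when [coupling partner] > cs5 (solubility = 43.0 mM, k = 0.123 /s)
    coupling partner + free catalyst + left-handed substrate → free catalyst + left-handed product (k = 3.42 /M²/s)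

In the neighbouring flask with 0.0037 M of racemization catalyst, the same subtraction gives a share of 56.8 %, above Thursday's, so exchange should carry the product past half of the charge. That flask gave 99.6 % with an excess of 98.5 %.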